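The readings are calculated on assumed constants; the scatter is artificial.

Should the next run be charged at 5 mol% or 12 mol% of initiator, and is it worth leaving beyond 25 min? Ash and elm differ in that loading, so I solved the two ends and joined them.

common to all: substrate 0.021 M; transfer agent 1.05 mM
- ash: partner 1 equiv; initiator 2.5 mol%; run made earlier
- elm: partner 1 equiv; initiator 7.3 mol%; run made earlier
- beta: partner 1.00 equiv; initiator 5 mol%; time 25 min
- delta: partner 1.00 equiv; initiator 12 mol%; time 25 min

| run | time / min | target / % | substrate / % | first chain carrier / % | side product / % |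
|---|---|---|---|---|---|
| ash | 4.00 | 44 | 54 | 0 | 0 |
| ash | 8.00 | 54 | 46 | 3 | 1 |
| ash | 10.0 | 54 | 47 | 3 | 1 |
| ash | 15.0 | 51 | 41 | 3 | 3 |
| ash | 20.0 | 55 | 45 | 2 | 2 |
| ash | 25.0 | 54 | 43 | 3 | 7 |
| elm | 1.33 | 60 | 42 | 0 | 0 |
| elm | 4.00 | 78 | 17 | 2 | 3 |
| elm | 8.00 | 81 | 11 | 3 | 3 |
| elm | 10.0 | 78 | 12 | 0 | 3 |
| elm | 15.0 | 79 | 12 | 3 | 8 |
| elm | 20.0 | 79 | 11 | 0 | 6 |
| elm | 25.0 | 80 | 8 | 0 | 4 |

(standard deviation of a reading: 2 percentage points)



* which of these there is most of at the end, counted by the substrate in it, beta (target / side product / substrate / first chain carrier)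
* which of these there is most of at the end, counted by the substrate in it, delta (target / side product / substrate / first chain carrier)
* final amount of the leader among these, as a percentage of the substrate charged, in beta
* final amount of the leader among these, as a percentage of the substrate charged, in delta

From 8.00 min on, the ash readings held substrate near 44.4%. From 8.00 min on, the elm readings held it near 10.8%, with target near 79.4%. Both runs had stalled, so I looked at the natural log of substrate charged over substrate left, divided by the loading. It read 32.5 for ash and 30.5 for elm. Their mean, 31.5, is my stall constant, and I held it for 1.05 mM of transfer agent and one equivalent of partner.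

Elm's balance lacked 9.80% of the substrate, and I subtracted that from both new flasks. So I reckoned beta at 20.7% substrate and 69.5% target, and delta at 2.29% substrate and 87.9% target. I would charge 12 mol% and stop at 25 min.

The forecast, on the ground that “the final conversion depends on its loading, not on time”, gave target at 71% for beta and target at 87% for delta, close to my figures but not the same. Beta ended with target at 71.6%, and delta with target at 86.6%.

    initiator → 2 initiating radical (k = 0.00100 s⁻¹)
    substrate + second chain carrier → released group + first chain carrier (k = 1.20 × 10⁶ M⁻¹ s⁻¹)
    2 first chain carrier → ended chains (k = 1.80 × 10⁷ M⁻¹ s⁻¹)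
    substrate + initiating radical → capped initiator + first chain carrier (k = 2.80 × 10⁵ M⁻¹ s⁻¹)
    transfer agent + first chain carrier → side product + idle radical (kL = 1.90 × 10⁵ M⁻¹ s⁻¹)
    partner → decomposed reagent (k = 0.00360 s⁻¹)
    2 idle radical → ended radicals (k = 3.90 × 10⁶ M⁻¹ s⁻¹)
    partner + first chain carrier → target + second chain carrier (k = 7.90 × 10⁵ M⁻¹ s⁻¹)

Beta's own stall constant came to 31.6 against my 31.5, and delta's substrate stood at 0% against my 2.29%. Beta stalled with initiator at 22% of its charge but partner, the limiting reagent, at 0%. Delta's target stood higher mainly because of its loading of initiator : 86.6% against 71.6% in delta at beta's loading. The neighbour of beta charged with 0.0042 M of transfer agent showed a stall constant of 10.9, a third of mine, with target at 34.4%.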